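Compare the two flasks at their first reading, then follow that comparison up the clock.

the same everywhere: partner 200 mM

| run | starting material | time |
|---|---|---|
| Tuesday's | 250 mM |  |
| Friday's | 750 mM |  |
| Thursday's | 250 mM | 80 h |

| run | time / h | [product] / mM |
|---|---|---|
| Tuesday's run | 6.7 | 65.9 |
| Tuesday's run | 13 | 106.9 |
| Tuesday's run | 20 | 129.9 |
| Tuesday's run | 27 | 141.6 |
| Tuesday's run | 33 | 141.7 |
| Tuesday's run | 40 | 144.9 |
| Friday's run | 6.7 | 128.6 |
| Friday's run | 13 | 179.2 |
| Friday's run | 20 | 189.7 |
| Friday's run | 27 | 195.0 |
| Friday's run | 33 | 195.4 |
| Friday's run | 40 | 194.4 |

(standard deviation of a reading: 1 mM)

1. how the opening rate goes with [starting material] round the charge of the Tuesday's run: the exponent of the rate at two percent of starting material gone to product (one fixed amount of product, the same in the runs compared)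
2. product in the Thursday's run at 80 h, as a share of the starting material charged

- Overall: starting material + partner -> product.
- Constant volume, constant temperature.
- "The second partner" is partner.
- An order is taken over about fifteen percent of the charge, up and down.

We count product as a fraction of the partner charge, which is the same in both flasks.

1. Opening, Friday's flask. At 6.7 h it holds 64.3 %. Partner charge over mean rate gives a time constant of 10.4 h.

2. Opening, Tuesday's flask. At 6.7 h it holds 32.9 %. Its time constant is 20.3 h, longer than Friday's.

3. The carried quantity. The starting material charge differs by a factor of 3.00, and the first readings by a factor of 1.95. We define the opening exponent as the log of the reading ratio over the log of the charge ratio. It comes to 0.609, and that is our estimate of the order.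

4. The drift. The ratio falls to 1.68 at 13 h. Friday's flask then holds 89.6 %, and partner is the limiting reagent by charge. So we use the first reading.

5. The late readings. From 27 h to 40 h Friday's flask stays level, reading 195.0 mM and then 194.4 mM. Over the same span Tuesday's flask creeps from 141.6 mM to 144.9 mM, a rise of 3.30 mM against a scatter of 1 mM per reading. Friday's flask ends at nearly all of the partner charge, and Tuesday's at 72.4 %.

6. Thursday's flask. It repeats Tuesday's charge, and 80 h is twice Tuesday's last time. Tuesday's last reading is 58.0 % of the starting material charged, and we take that share, leaving the creep out of our reckoning.

The forecast gives 0.88 and 58 %: “That implies an order slightly below one”. Our exponent is lower than its order, while its Thursday share matches ours.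

    starting material + partner → intermediate (0.6840 /M/h)
    intermediate → product (0.2812 /h)
    2 partner → lost reagent (0.06264 /M/h)
    starting material → decomposed substrate (0.03996 /h)

The flask gives an exponent of 0.57, and Thursday's flask reaches 59.7 % of the starting material charged. At one fixed amount of product, Tuesday's flask runs at 7.7 mM/h and Friday's at 14 mM/h, a ratio of 1.8. The opening exponent, applied to Tuesday's rate, gives 15.0 mM/h for Friday's flask, against the 14 mM/h it shows.

The numbers in the tables are calculated for an exercise; scatter was added.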